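If a link can fall back into its two ends, step 1 by itself heads for a resting amount of links, and in these flasks the length of the chains follows from the links present.

| setting | epsilon | alpha |
|---|---|---|
| first end groups | 1.0 M | 1.0 M |
| second end groups | 0.950 M | 0.250 M |
| time | 25 s | 25 s |

    first end groups + second end groups ⇌ links (K1 = 38 L mol⁻¹, k1 = 0.097 L mol⁻¹ s⁻¹)
    links → over-reaction product (k2 = 9.1 × 10⁻⁵ s⁻¹)

- each molecule carries two end groups: a chain counts once for every two ends that are left, dead ends included; the units are half of the end groups of the two monomers charged
- a link that another step uses up counts as cut, two dead ends; so do two ends of one kind that react with each other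
- run time (epsilon): 25 s

1. which of the two ends with the longer chains by the average number of monomer units in a chain (unreacted monomers counted as chains of one) ("neither" if they lie within 10%) (epsilon / alpha / neither)
2. average number of monomer units in a chain (unreacted monomers counted as chains of one) at the end, epsilon
3. average number of monomer units in a chain (unreacted monomers counted as chains of one) at the end, alpha

Let U be the units, half the end groups charged, and L the links. Each link joins two chains into one, so the length is U/(U−L). But the half-life of links by step 2 alone is 130 min, far longer than the run of 25 s, so I reckon with step 1 by itself.

Step 1 need not reach rest within the run. Its net rate is k1(a−L)(b−L), where a is the resting amount of links under step 1 by itself and b the other root, and a·b equals the product of the two end-group charges. So (b−L)/(a−L) = (b/a)·exp(t/τ). In alpha, 13.0 s is the value of τ = 1/(k1(b−a)), the settling time (relaxation time). There a is 0.242 M, which gives L = 0.214 M and length 1.52.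

In epsilon, τ is 31.7 s and a is 0.826 M, which gives L = 0.668 M and length 3.18. So I expect epsilon to have the longer chains.

The forecast says epsilon, with 3.17 (3.05 to 3.3) for epsilon and 1.52 (1.48 to 1.56) for alpha, because “the near-balanced epsilon charge gives clearly longer chains”.

The simulation gives epsilon, with 3.17 for epsilon and 1.52 for alpha.

The run spans 0.789 settling times in epsilon and 1.92 in alpha, and neither flask has stopped changing. At 250 s, epsilon stands at 5.88, with over-reaction product at 1.74% of the first end groups charged. Alpha stands at 1.61 at 250 s, a smaller gain.

The neighbour of alpha with 0.062 M of second end groups has τ = 10.7 s, which gives L = 0.0548 M and length 1.12. The simulation gives 1.11.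

Its constants belong to no real substance; the run is a simulation.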